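J is the reagent and X the substrate, and

1. which flask leads in amount of XJ, in percent of the X charged ("all alike" within 1.5 percentage points) (epsilon / delta / alpha / all alike)
2. how much XJ is there at the end, in percent of the X charged: epsilon
3. how much XJ is there at the end, in percent of the X charged: delta
4. how much XJ is there at the end, in percent of the X charged: alpha

 is what I have to answer for these flasks:

| flask | X | J | temperature | remark | time |
|---|---|---|---|---|---|
| south-west | 0.40 M (in portions, 4) | 1.44 M | 10 °C | run made earlier; portions every 12 s |  |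
| east | 1.6 M (in portions, 4) | 1.44 M | 43 °C | run made earlier; portions every 12 s |  |
| south | 0.80 M (in portions, 4) | 0.72 M | 10 °C | run made earlier; portions every 12 s |  |
| epsilon | 0.80 M (in portions, 4) | 1.44 M | −5 °C | the portions of X follow each other after 12 s, the first at the start | 30 min |
| delta | 0.80 M (in portions, 4) | 1.44 M | 25 °C | the portions of X follow each other after 12 s, the first at the start | 30 min |
| alpha | 0.80 M (in portions, 4) | 1.44 M | 55 °C | the portions of X follow each other after 12 s, the first at the start | 30 min |

- south-west (time / min: XJ / %, X / %): 1.33: 11.5, 88.8; 2.00: 17.6, 80.4; 3.00: 25.6, 69.3; 5.00: 34.7, 56.8; 8.00: 42.7, 44.3; 12.0: 42.4, 35.6; 20.0: 42.0, 27.2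
- east (time / min: XJ / %, X / %): 0.500: 14.3, 52.3; 1.00: 18.3, 56.0; 1.33: 14.0, 46.3; 2.00: 9.2, 34.8; 2.50: 8.1, 34.0; 3.00: 5.7, 29.0; 4.00: 5.9, 24.8
- south (time / min: XJ / %, X / %): 1.33: 6.4, 95.1; 5.00: 18.1, 77.3; 8.00: 23.1, 68.7; 12.0: 23.6, 59.4; 20.0: 24.0, 50.2

(each reading ± 1 percentage point)



I count turnovers. From 2.00 min to 5.00 min the south-west X falls at a pseudo-first-order rate of 0.116 min⁻¹, and the east X from 1.00 min to 2.00 min at 0.476 min⁻¹. Taking the mean cJ from the X lost and rescaling to cJ of 1.44 M, these become 0.127 min⁻¹ at 10 °C and 1.21 min⁻¹ at 43 °C. Drawing the logarithm of the rate as a straight line in temperature through these two points, and extending it beyond them for epsilon and alpha, I get the turnover count, the rate times the time, which is my estimate of the number of X lifetimes in the flask: 1.37 for epsilon, 10.6 for delta and 82.4 for alpha. The portions are in after 36.0 s, far less than 30 min, so I ignore them.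

Two versions solve in the head. If nothing consumes XJ, its share is one minus exp(−N), which for epsilon is 74.5%. If XJ goes as readily as it forms, its share is N·exp(−N), which is 34.8% and peaks at one turnover. I place epsilon between them: the south-west XJ reads flat from 8.00 min to 20.0 min while X falls from 44.3% to 27.2%, so I take XJ to be consumed there. Yet at 1.02 turnovers the south-west reading of 42.7% stands 5.9 percentage points above the lower version. Carrying that gap over from south-west, which differs from epsilon in its charge of X and its temperature, I commit to 40.8% for epsilon, and I expect epsilon to lead, since its count is past the one-turnover peak of the lower version and is the lowest of the three.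

The forecast says epsilon leads, with 35% for epsilon, which is lower than mine, 10% for delta and 2% for alpha: “XJ peaks early and then decays to roughly 10%”, it says of delta.

The flasks give 39.9% in epsilon, 6.35% in delta and 0.120% in alpha, so epsilon leads.

    X + 2 J → E (k = 2.60 × 10⁻⁴ M⁻² s⁻¹, Ea = 53.0 kJ mol⁻¹)
    J + XJ → JXJ (k = 0.00110 M⁻¹ s⁻¹, Ea = 62.0 kJ mol⁻¹)
    X + J ⇌ XJ (K = 1.00 M⁻¹, k = 0.00510 M⁻¹ s⁻¹, Ea = 58.0 kJ mol⁻¹, ΔH = −27.0 kJ mol⁻¹)
    X + XJ → XXJ (k = 0.00380 M⁻¹ s⁻¹, Ea = 69.0 kJ mol⁻¹)
    (constants at 25 °C)

At 30.0 min epsilon makes XJ 2.37 times as fast as it uses it up, each step taken net. Left until 50 min, the same flask counts 2.28 turnovers, which puts the versions at 89.8% and 23.3%, and the lower version plus my gap at 29.2%. The flask holds 43.9% of XJ, more than that reckoning gives, and where the count leaves 10.2% of X, it has 31.9% of X left.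

(The numbers in the tables were generated by integration from invented constants; the scatter is artificial.)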